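**Retrosynthetic overview**
- The target is an (S)-isoflavanone whose two prenyl groups each sit ortho to an oxygen with its other ortho carbon blocked: C6 of ring A next to O5 (other neighbour C4a, the ring fusion) and C5' of ring B next to O4' (other neighbour C3', oxygen-bearing). Both aryl–prenyl bonds are therefore cut back to O5- and O4'-(1,1-dimethylallyl) ethers, joined by one double aromatic Claisen rearrangement; only 4'-O-methylation and MOM removal follow.
- C3–H of an isoflavanone is base-labile and the 5-OH of the ketone is chelated, so the two tertiary ethers are installed while C4 is still a carbinol. The sequence is isoflavone → cis-(3S,4S)-isoflavan-4-ol (transfer-hydrogenation cascade with dynamic kinetic resolution, sets C3) → debenzylation → Pd-catalysed double O-alkylation → Dess–Martin oxidation to the (S)-ketone precursor.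
- Ring order: ring A comes from phloroacetophenone; the pyranone ring C is closed by iodocyclisation of an enaminone; ring B is attached by Suzuki coupling of the 3-iodochromone with an arylboronate made from 5-bromosalicylaldehyde.

Key step: step 15

Assumption: the (S,S)-TsDPEN–Ru catalyst is taken to give the 4S carbinol, as it does with 1-tetralone and 4-chromanone; the cis relationship then makes C3 S. If the opposite sense were found, the (R,R) catalyst would be used.

**Step 1**
Reactants: 1 2,4,6-trihydroxyacetophenone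
Product: 2 1-[2,6-dihydroxy-4-(methoxymethoxy)phenyl]ethanone
Conditions: MOMCl (1.0 equiv, slow addition), i-Pr2NEt, CH2Cl2, 0 °C
Reagents that add atoms: chloromethyl methyl ether, COCCl
Why: The 4-OH, para to the acetyl group, is the most acidic hydroxyl and the one least tied up in hydrogen bonding to the carbonyl, so one equivalent of MOMCl should etherify it first (Williamson-type O-alkylation), with over-alkylated material removed by chromatography.

**Step 2**
Reactants: 2 1-[2,6-dihydroxy-4-(methoxymethoxy)phenyl]ethanone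
Product: 3 1-[2-(benzyloxy)-6-hydroxy-4-(methoxymethoxy)phenyl]ethanone
Conditions: BnBr (1.05 equiv), K2CO3, acetone, reflux
Reagents that add atoms: benzyl bromide, BrCc1ccccc1
Why: Williamson etherification of one of the two equivalent ortho hydroxyls leaves the other locked in a strong hydrogen bond to the ketone, which should stop a second benzylation under mild carbonate conditions.

**Step 3**
Reactants: 3 1-[2-(benzyloxy)-6-hydroxy-4-(methoxymethoxy)phenyl]ethanone
Product: 4 (E)-1-[2-(benzyloxy)-6-hydroxy-4-(methoxymethoxy)phenyl]-3-(dimethylamino)prop-2-en-1-one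
Conditions: DMF dimethyl acetal, PhMe, 90 °C
Reagents that add atoms: N,N-dimethylformamide dimethyl acetal, COC(OC)N(C)C
Why: Condensation of the methyl ketone with the amide acetal gives the vinylogous amide (enaminone formation), and the chelated phenol is not alkylated.

**Step 4**
Reactants: 4 (E)-1-[2-(benzyloxy)-6-hydroxy-4-(methoxymethoxy)phenyl]-3-(dimethylamino)prop-2-en-1-one
Product: 5 5-(benzyloxy)-3-iodo-7-(methoxymethoxy)-4H-chromen-4-one
Conditions: I2, pyridine, CHCl3, rt
Reagents that add atoms: iodine, II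
Why: Electrophilic iodination of the enaminone α-carbon, attack of the free phenol on the iminium carbon and loss of dimethylamine close the pyranone ring (iodocyclisation of a 2-hydroxyaryl enaminone to a 3-iodochromone), while pyridine keeps the medium non-acidic for the MOM ether.

**Step 5**
Reactants: 6 5-bromo-2-hydroxybenzaldehyde
Product: 7 2-(benzyloxy)-5-bromobenzaldehyde
Conditions: BnBr, K2CO3, DMF, rt
Reagents that add atoms: benzyl bromide, BrCc1ccccc1
Why: Williamson etherification of the only phenol.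

**Step 6**
Reactants: 7 2-(benzyloxy)-5-bromobenzaldehyde
Product: 9 2-(benzyloxy)-5-bromophenol, via 2-(benzyloxy)-5-bromophenyl formate 8 (not isolated)
Conditions: mCPBA, CH2Cl2, rt; then K2CO3 (cat.), MeOH, rt
Reagents that add atoms: 3-chloroperbenzoic acid, OOC(=O)c1cccc(Cl)c1
Why: Baeyer–Villiger oxidation of the ortho-alkoxybenzaldehyde proceeds with migration of the electron-rich aryl group to the formate, which is methanolysed to the phenol; this turns the formyl carbon into the future 3'-oxygen.

**Step 7**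
Reactants: 9 2-(benzyloxy)-5-bromophenol
Product: 10 1-(benzyloxy)-4-bromo-2-(methoxymethoxy)benzene
Conditions: MOMCl, i-Pr2NEt, CH2Cl2, 0 °C → rt
Reagents that add atoms: chloromethyl methyl ether, COCCl
Why: Standard MOM protection of a phenol (O-alkylation with an α-chloro ether).

**Step 8**
Reactants: 10 1-(benzyloxy)-4-bromo-2-(methoxymethoxy)benzene
Product: 11 2-[4-(benzyloxy)-3-(methoxymethoxy)phenyl]-4,4,5,5-tetramethyl-1,3,2-dioxaborolane
Conditions: B2pin2, Pd(dppf)Cl2 (3 mol%), KOAc, 1,4-dioxane, 90 °C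
Reagents that add atoms: bis(pinacolato)diboron, CC1(C)OB(OC1(C)C)B1OC(C)(C)C(C)(C)O1
Why: Miyaura borylation of an aryl bromide; the benzyl and MOM ethers are inert to Pd(0)/acetate.

**Step 9**
Reactants: 5 5-(benzyloxy)-3-iodo-7-(methoxymethoxy)-4H-chromen-4-one; 11 2-[4-(benzyloxy)-3-(methoxymethoxy)phenyl]-4,4,5,5-tetramethyl-1,3,2-dioxaborolane
Product: 12 5-(benzyloxy)-3-[4-(benzyloxy)-3-(methoxymethoxy)phenyl]-7-(methoxymethoxy)-4H-chromen-4-one
Conditions: Pd(dppf)Cl2 (5 mol%), 2 M aq K2CO3, DME, 70 °C
Reagents that add atoms: none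
Why: Suzuki–Miyaura coupling of a 3-iodochromone with an arylboronate is the standard convergent isoflavone synthesis, and the mild carbonate base avoids opening the pyranone ring.

**Step 10**
Reactants: 12 5-(benzyloxy)-3-[4-(benzyloxy)-3-(methoxymethoxy)phenyl]-7-(methoxymethoxy)-4H-chromen-4-one
Product: 14 (3S,4S)-5-(benzyloxy)-3-[4-(benzyloxy)-3-(methoxymethoxy)phenyl]-7-(methoxymethoxy)chroman-4-ol (3,4-cis), via racemic isoflavanone 13 (not isolated)
Conditions: RuCl[(S,S)-TsDPEN](p-cymene) (5 mol%), HCO2H/Et3N (1:3), EtOAc, 40 °C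
Reagents that add atoms: none
Why: The Ru hydride first reduces the chromone C2=C3 bond to isoflavanone 13, whose C3 epimerises quickly in the amine-rich medium, and asymmetric transfer hydrogenation with dynamic kinetic resolution then reduces only the epimer whose catalyst-preferred carbonyl face (the one giving 4S) lies anti to the C3 aryl group, so the cis-(3S,4S) carbinol should result and C3 is set here.

**Step 11**
Reactants: 14 (3S,4S)-5-(benzyloxy)-3-[4-(benzyloxy)-3-(methoxymethoxy)phenyl]-7-(methoxymethoxy)chroman-4-ol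
Product: 15 (3S,4S)-3-[4-hydroxy-3-(methoxymethoxy)phenyl]-7-(methoxymethoxy)chroman-4,5-diol
Conditions: H2 (1 atm), 5% Pd/C, NaHCO3 (solid), EtOAc, rt; stopped at full debenzylation; base-washed silica
Reagents that add atoms: none
Why: Hydrogenolysis of aryl benzyl ethers is much faster than cleavage of the benzylic C4–OH bond, which needs acid, so under neutral, bicarbonate-buffered aprotic conditions only the two benzyl groups should be lost and C3/C4 are untouched.

**Step 12**
Reactants: 16 2-methylbut-3-en-2-ol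
Product: 17 tert-butyl 2-methylbut-3-en-2-yl carbonate
Conditions: n-BuLi, THF, −78 °C; then Boc2O, −78 °C → rt
Reagents that add atoms: di-tert-butyl dicarbonate, CC(C)(C)OC(=O)OC(=O)OC(C)(C)C
Why: Acylation of the lithium tert-alkoxide with Boc2O gives the mixed allylic carbonate needed as the π-allyl precursor.

**Step 13**
Reactants: 15 (3S,4S)-3-[4-hydroxy-3-(methoxymethoxy)phenyl]-7-(methoxymethoxy)chroman-4,5-diol; 17 tert-butyl 2-methylbut-3-en-2-yl carbonate (3 equiv)
Product: 18 (3S,4S)-7-(methoxymethoxy)-5-(2-methylbut-3-en-2-yloxy)-3-[3-(methoxymethoxy)-4-(2-methylbut-3-en-2-yloxy)phenyl]chroman-4-ol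
Conditions: Pd(PPh3)4 (5 mol%), THF, 0 °C → rt, short reaction time
Reagents that add atoms: none
Why: In this Tsuji–Trost O-allylation Pd(0) ionises 17 to a π-(dimethylallyl)palladium complex, CO2 and tert-butoxide, and the two phenoxides attack the more substituted allyl terminus under kinetic control to give the tertiary ethers; the C4–OH is far less acidic and stays free, and at the carbinol level the 5-OH is not chelated to a ketone and C3 cannot epimerise.

**Step 14**
Reactants: 18 (3S,4S)-7-(methoxymethoxy)-5-(2-methylbut-3-en-2-yloxy)-3-[3-(methoxymethoxy)-4-(2-methylbut-3-en-2-yloxy)phenyl]chroman-4-ol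
Product: 19 (S)-7-(methoxymethoxy)-5-(2-methylbut-3-en-2-yloxy)-3-[3-(methoxymethoxy)-4-(2-methylbut-3-en-2-yloxy)phenyl]chroman-4-one
Conditions: Dess–Martin periodinane, pyridine, CH2Cl2, 0 °C
Reagents that add atoms: none
Why: Dess–Martin oxidation of the secondary benzylic carbinol is fast at 0 °C, and the pyridine buffer protects the acid-labile tertiary allyl ethers and MOM groups while being too weak a base to enolise the new ketone, so C3 should stay S.

**Step 15**
Reactants: 19 (S)-7-(methoxymethoxy)-5-(2-methylbut-3-en-2-yloxy)-3-[3-(methoxymethoxy)-4-(2-methylbut-3-en-2-yloxy)phenyl]chroman-4-one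
Product: 21 (S)-5-hydroxy-3-[4-hydroxy-3-(methoxymethoxy)-5-(3-methylbut-2-enyl)phenyl]-7-(methoxymethoxy)-6-(3-methylbut-2-enyl)chroman-4-one, via A-ring mono-Claisen phenol 20 (not isolated)
Conditions: degassed PhMe, 110 °C, sealed tube
Reagents that add atoms: none
Why: Each aryl 1,1-dimethylallyl ether undergoes a concerted suprafacial [3,3]-sigmatropic shift (aromatic Claisen rearrangement) through a chair-like six-membered transition state in which the terminal vinyl CH2 bonds to the free ortho carbon, so the allyl unit is inverted and arrives as a 3,3-dimethylallyl group, and the ortho-dienone then enolises to the phenol. No ring is closed and no stereocentre is formed. The selectivity needed is regiochemical and is built into the substrate: O5 can deliver only to C6 because its other ortho carbon C4a is the ring fusion, and O4' only to C5' because C3' carries the MOM-oxygen, and a shift onto a blocked carbon cannot aromatise and reverts. Relief of the gem-dimethyl congestion, and for O5 the peri C4 carbonyl that chelates the new 5-OH, should let both shifts run near 110 °C in a neutral non-polar solvent, the A-ring ether probably first (20). Without acid or base the ketone C3–H should not enolise, so the S centre should be carried through, and onward para (Cope) migration is disfavoured because C6 and C5' carry a hydrogen that is lost in the fast tautomerisation.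

**Step 16**
Reactants: 21 (S)-5-hydroxy-3-[4-hydroxy-3-(methoxymethoxy)-5-(3-methylbut-2-enyl)phenyl]-7-(methoxymethoxy)-6-(3-methylbut-2-enyl)chroman-4-one
Product: 22 (S)-5-hydroxy-3-[4-methoxy-3-(methoxymethoxy)-5-(3-methylbut-2-enyl)phenyl]-7-(methoxymethoxy)-6-(3-methylbut-2-enyl)chroman-4-one
Conditions: TMSCHN2 (excess), MeOH/PhMe (1:4), rt
Reagents that add atoms: trimethylsilyldiazomethane, C[Si](C)(C)C=[N+]=[N-]
Why: Diazomethane-type O-methylation needs proton transfer from the phenol, so the free 4'-OH reacts while the 5-OH, held in the hydrogen bond to C4=O, should not, and the base-free medium leaves C3 alone.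

**Step 17**
Reactants: 22 (S)-5-hydroxy-3-[4-methoxy-3-(methoxymethoxy)-5-(3-methylbut-2-enyl)phenyl]-7-(methoxymethoxy)-6-(3-methylbut-2-enyl)chroman-4-one
Product: 23 (S)-5,7-dihydroxy-3-[3-hydroxy-4-methoxy-5-(3-methylbut-2-enyl)phenyl]-6-(3-methylbut-2-enyl)chroman-4-one (CNP0327275.1)
Conditions: 3 M aq HCl, MeOH, rt
Reagents that add atoms: none
Why: Acid-catalysed transacetalisation removes both phenolic MOM ethers at room temperature, conditions mild enough that the trisubstituted prenyl alkenes should not cyclise onto the neighbouring phenols and the chelated ketone should not enolise.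

**Compound list**
1 | 2,4,6-trihydroxyacetophenone | CC(=O)c1c(O)cc(O)cc1O | starting material
2 | 1-[2,6-dihydroxy-4-(methoxymethoxy)phenyl]ethanone | CC(=O)c1c(O)cc(OCOC)cc1O | intermediate
3 | 1-[2-(benzyloxy)-6-hydroxy-4-(methoxymethoxy)phenyl]ethanone | CC(=O)c1c(O)cc(OCOC)cc1OCc1ccccc1 | intermediate
4 | (E)-1-[2-(benzyloxy)-6-hydroxy-4-(methoxymethoxy)phenyl]-3-(dimethylamino)prop-2-en-1-one | CN(C)/C=C/C(=O)c1c(O)cc(OCOC)cc1OCc1ccccc1 | intermediate
5 | 5-(benzyloxy)-3-iodo-7-(methoxymethoxy)-4H-chromen-4-one | O=c1c(I)coc2cc(OCOC)cc(OCc3ccccc3)c12 | intermediate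
6 | 5-bromo-2-hydroxybenzaldehyde | O=Cc1cc(Br)ccc1O | starting material
7 | 2-(benzyloxy)-5-bromobenzaldehyde | O=Cc1cc(Br)ccc1OCc1ccccc1 | intermediate
8 | 2-(benzyloxy)-5-bromophenyl formate | O=COc1cc(Br)ccc1OCc1ccccc1 | intermediate
9 | 2-(benzyloxy)-5-bromophenol | Oc1cc(Br)ccc1OCc1ccccc1 | intermediate
10 | 1-(benzyloxy)-4-bromo-2-(methoxymethoxy)benzene | COCOc1cc(Br)ccc1OCc1ccccc1 | intermediate
11 | 2-[4-(benzyloxy)-3-(methoxymethoxy)phenyl]-4,4,5,5-tetramethyl-1,3,2-dioxaborolane | COCOc1cc(B2OC(C)(C)C(C)(C)O2)ccc1OCc1ccccc1 | intermediate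
12 | 5-(benzyloxy)-3-[4-(benzyloxy)-3-(methoxymethoxy)phenyl]-7-(methoxymethoxy)-4H-chromen-4-one | O=c1c(-c2ccc(OCc3ccccc3)c(OCOC)c2)coc2cc(OCOC)cc(OCc3ccccc3)c12 | intermediate
13 | rac-5-(benzyloxy)-3-[4-(benzyloxy)-3-(methoxymethoxy)phenyl]-7-(methoxymethoxy)chroman-4-one | O=C1C(c2ccc(OCc3ccccc3)c(OCOC)c2)COc2cc(OCOC)cc(OCc3ccccc3)c12 | intermediate
14 | (3S,4S)-5-(benzyloxy)-3-[4-(benzyloxy)-3-(methoxymethoxy)phenyl]-7-(methoxymethoxy)chroman-4-ol | O[C@H]1[C@@H](c2ccc(OCc3ccccc3)c(OCOC)c2)COc2cc(OCOC)cc(OCc3ccccc3)c12 | intermediate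
15 | (3S,4S)-3-[4-hydroxy-3-(methoxymethoxy)phenyl]-7-(methoxymethoxy)chroman-4,5-diol | O[C@H]1[C@@H](c2ccc(O)c(OCOC)c2)COc2cc(OCOC)cc(O)c12 | intermediate
16 | 2-methylbut-3-en-2-ol | C=CC(C)(C)O | starting material
17 | tert-butyl 2-methylbut-3-en-2-yl carbonate | C=CC(C)(C)OC(=O)OC(C)(C)C | intermediate
18 | (3S,4S)-7-(methoxymethoxy)-5-(2-methylbut-3-en-2-yloxy)-3-[3-(methoxymethoxy)-4-(2-methylbut-3-en-2-yloxy)phenyl]chroman-4-ol | O[C@H]1[C@@H](c2ccc(OC(C)(C)C=C)c(OCOC)c2)COc2cc(OCOC)cc(OC(C)(C)C=C)c12 | intermediate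
19 | (S)-7-(methoxymethoxy)-5-(2-methylbut-3-en-2-yloxy)-3-[3-(methoxymethoxy)-4-(2-methylbut-3-en-2-yloxy)phenyl]chroman-4-one | O=C1[C@@H](c2ccc(OC(C)(C)C=C)c(OCOC)c2)COc2cc(OCOC)cc(OC(C)(C)C=C)c12 | intermediate
20 | (S)-5-hydroxy-7-(methoxymethoxy)-6-(3-methylbut-2-enyl)-3-[3-(methoxymethoxy)-4-(2-methylbut-3-en-2-yloxy)phenyl]chroman-4-one | O=C1[C@@H](c2ccc(OC(C)(C)C=C)c(OCOC)c2)COc2cc(OCOC)c(CC=C(C)C)c(O)c12 | intermediate
21 | (S)-5-hydroxy-3-[4-hydroxy-3-(methoxymethoxy)-5-(3-methylbut-2-enyl)phenyl]-7-(methoxymethoxy)-6-(3-methylbut-2-enyl)chroman-4-one | O=C1[C@@H](c2cc(CC=C(C)C)c(O)c(OCOC)c2)COc2cc(OCOC)c(CC=C(C)C)c(O)c12 | intermediate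
22 | (S)-5-hydroxy-3-[4-methoxy-3-(methoxymethoxy)-5-(3-methylbut-2-enyl)phenyl]-7-(methoxymethoxy)-6-(3-methylbut-2-enyl)chroman-4-one | O=C1[C@@H](c2cc(CC=C(C)C)c(OC)c(OCOC)c2)COc2cc(OCOC)c(CC=C(C)C)c(O)c12 | intermediate
23 | (S)-5,7-dihydroxy-3-[3-hydroxy-4-methoxy-5-(3-methylbut-2-enyl)phenyl]-6-(3-methylbut-2-enyl)chroman-4-one | COc1c(O)cc([C@H]2COc3cc(O)c(CC=C(C)C)c(O)c3C2=O)cc1CC=C(C)C | target

**Totals**
Total step count: 17. Longest linear sequence: 12 steps (steps 1–4, 9–11, 13–17; the ring-B branch through steps 5–8 is equally long).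

**Steps most likely to fail**

Step 15 (key step). Heating the ketone may enolise C3 and erode the S configuration, the second rearrangement may stall, or a freshly formed ortho-prenylphenol may add across its own alkene. Fallback: move the rearrangement one stage earlier, where C3 carries no adjacent carbonyl. Starting from carbinol 18, the double Claisen rearrangement (degassed PhMe, 100–110 °C, or Eu(fod)3 catalysis in CHCl3 at lower temperature) should give (3S,4S)-3-[4-hydroxy-3-(methoxymethoxy)-5-(3-methylbut-2-enyl)phenyl]-7-(methoxymethoxy)-6-(3-methylbut-2-enyl)chroman-4,5-diol F1. Chemoselective oxidation of its ortho-hydroxybenzylic C4 carbinol with activated MnO2 in CH2Cl2 at rt, neutral conditions that leave the phenols and C3 alone, then rejoins the route at 21.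

Step 13. The π-allyl palladium chemistry may deliver the linear prenyl ether (isomerisation of the tertiary ether on prolonged contact with Pd(0)) or stop at mono-alkylation at the more hindered 5-OH. Fallback: from triol 15, copper-catalysed propargylation of both phenols (3-chloro-3-methylbut-1-yne, DBU, CuCl2·2H2O cat., MeCN, 0 °C), which cannot give a linear isomer, should give (3S,4S)-7-(methoxymethoxy)-5-(2-methylbut-3-yn-2-yloxy)-3-[3-(methoxymethoxy)-4-(2-methylbut-3-yn-2-yloxy)phenyl]chroman-4-ol F2. Semihydrogenation (H2, Lindlar catalyst, quinoline, EtOAc) then returns to 18.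

Step 11. The electron-rich, doubly ortho/para-oxygenated benzylic C4–OH may be hydrogenolysed or dehydrated to the isoflav-3-ene along with the benzyl ethers. Fallback: oxidise before debenzylating. From 14, Dess–Martin oxidation (pyridine buffer, CH2Cl2, 0 °C) gives (S)-5-(benzyloxy)-3-[4-(benzyloxy)-3-(methoxymethoxy)phenyl]-7-(methoxymethoxy)chroman-4-one F3. Neutral hydrogenolysis (H2, Pd/C, EtOAc) then gives (S)-5-hydroxy-3-[4-hydroxy-3-(methoxymethoxy)phenyl]-7-(methoxymethoxy)chroman-4-one F4, where the chelated ketone resists over-reduction. Double O-alkylation of F4 with carbonate 17 and Pd(PPh3)4 in THF at 0 °C, kept short to limit C3 epimerisation, rejoins the route at 19.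

**Further compounds**
F1 | step 15 | (3S,4S)-3-[4-hydroxy-3-(methoxymethoxy)-5-(3-methylbut-2-enyl)phenyl]-7-(methoxymethoxy)-6-(3-methylbut-2-enyl)chroman-4,5-diol | O[C@H]1[C@@H](c2cc(CC=C(C)C)c(O)c(OCOC)c2)COc2cc(OCOC)c(CC=C(C)C)c(O)c12
F2 | step 13 | (3S,4S)-7-(methoxymethoxy)-5-(2-methylbut-3-yn-2-yloxy)-3-[3-(methoxymethoxy)-4-(2-methylbut-3-yn-2-yloxy)phenyl]chroman-4-ol | O[C@H]1[C@@H](c2ccc(OC(C)(C)C#C)c(OCOC)c2)COc2cc(OCOC)cc(OC(C)(C)C#C)c12
F3 | step 11 | (S)-5-(benzyloxy)-3-[4-(benzyloxy)-3-(methoxymethoxy)phenyl]-7-(methoxymethoxy)chroman-4-one | O=C1[C@@H](c2ccc(OCc3ccccc3)c(OCOC)c2)COc2cc(OCOC)cc(OCc3ccccc3)c12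
F4 | step 11 | (S)-5-hydroxy-3-[4-hydroxy-3-(methoxymethoxy)phenyl]-7-(methoxymethoxy)chroman-4-one | O=C1[C@@H](c2ccc(O)c(OCOC)c2)COc2cc(OCOC)cc(O)c12
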